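**Retrosynthetic overview**
1. The aryl ester is made last: acylation of the C6 carbinol with a protected 4‑hydroxybenzoic acid, then release of the phenol.
2. The seven‑membered ring is closed by ring‑closing metathesis (C8=C9) of a vinyl ketone with a 2‑methylallyl side chain.
3. The C4 carbinol comes from isopropyl addition to a cyclopentanone carbonyl, anti to the C5 side chain.
4. Key step: a one‑flask, three‑component union on 3‑methylcyclopent‑2‑en‑1‑one. An acryloyl anion equivalent (metallated methoxyallene) adds enantioselectively in conjugate fashion (C1–C10 bond, quaternary C1), and the enolate is captured by 3‑methylbut‑3‑enal (C5–C6 bond).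
5. Ring order: the five‑membered ring is bought with the enone; the seven‑membered ring is formed at the end.

Assumption: positions are named by daucane numbering (C1 angular‑methyl carbon, C2/C3 ring CH2, C4 isopropyl carbinol, C5 ring‑fusion CH, C6 acyloxy carbon, C7 CH2, C8 vinylic methyl carbon, C9 vinylic CH, C10 ketone), and methoxyallene is taken as a purchasable reagent.

**Route**

Step 1
Reactants: 1 3-methylbut-3-en-1-ol
Product: 2 3-methylbut-3-enal
Conditions: Dess–Martin periodinane, CH2Cl2, 0 °C; diluted with pentane, filtered through a short pad of basic alumina, solution kept over 4 Å molecular sieves and used at once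
Reagents that add atoms: none
Why: Dess–Martin oxidation of the primary homoallylic alcohol is non‑basic, so the β,γ‑unsaturated aldehyde forms without the double bond moving into conjugation, and the alumina filtration removes the acetic acid before the aldehyde meets the enolate; no stereocentre is made.

Step 2
Reactants: 3 3-methylcyclopent-2-en-1-one; 4 methoxyallene (1-methoxypropa-1,2-diene); 2 3-methylbut-3-enal
Product: 8 (2S,3S)-2-[(1S)-1-hydroxy-3-methylbut-3-en-1-yl]-3-(1-methoxypropa-1,2-dien-1-yl)-3-methylcyclopentan-1-one, via 1-lithio-1-methoxyallene 5 (not isolated), via (1-methoxyallenyl)dimethylaluminium 6 (not isolated), via aluminium enolate 7 (not isolated)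
Conditions: 4 (1.6 equiv), n-BuLi (1.5 equiv), THF, −40 °C; Me2AlCl (1.5 equiv), −78 °C; then 3 (1.0 equiv), Cu(OTf)2 (5 mol %), chiral sulfonate-bearing 4,5-diphenylimidazolinium salt (carbene precursor, 5 mol %, antipode giving Si-face delivery), THF, −78 to −30 °C; then 2 (3 equiv), −78 °C; aq. potassium sodium tartrate work-up
Reagents that add atoms: n-butyllithium, [Li]CCCC; dimethylaluminium chloride, C[Al](C)Cl
Why: Proposed new method: lithiated methoxyallene is an established acryloyl anion equivalent, and after transmetalation to aluminium, Cu(OTf)2 bound to the chiral N‑heterocyclic carbene should transfer its sp2 carbon to the Si face of the enone β‑carbon (closest known reaction type: Cu(OTf)2/chiral carbene‑catalysed enantioselective conjugate addition of aryl‑, alkenyl‑ and silyl‑vinyl(dimethyl)aluminium reagents, made from the organolithium and Me2AlCl, to 3‑methylcyclopentenone), so the catalyst sets C1, the regiodefined dimethylaluminium enolate then attacks the aldehyde on the face opposite the larger, branched methoxyallenyl group (C5, side chain trans to it), and the closed Zimmerman–Traxler transition state of the ring E‑enolate gives the anti aldol (C6).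

Step 3
Reactants: 8
Product: 10 1-[(1S,2S,3R)-3-hydroxy-2-[(1S)-1-hydroxy-3-methylbut-3-en-1-yl]-1-methyl-3-(propan-2-yl)cyclopentyl]prop-2-en-1-one, via allenyl ether diol 9 (not isolated)
Conditions: i-PrLi (3 equiv), CeCl3 (3 equiv, dried), THF, −78 °C; then 1 M aq. HCl, THF, 0 °C, 15 min
Reagents that add atoms: isopropyllithium, CC(C)[Li]; water, O
Why: Addition of i-PrCeCl2 under Imamoto conditions (low basicity, so little enolisation or retro‑aldol) attacks the cyclopentanone on the face opposite the adjacent C5 side chain, placing isopropyl trans and hydroxyl cis to it (C4), and the brief acidic work‑up hydrolyses the 1‑methoxyallene enol ether to the vinyl ketone.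

Step 4
Reactants: 10
Product: 11 (1R,3aS,8S,8aS)-1,8-dihydroxy-3a,6-dimethyl-1-(propan-2-yl)-1,2,3,3a,8,8a-hexahydroazulen-4(7H)-one
Conditions: second-generation Hoveyda–Grubbs catalyst (5 mol %), toluene (0.005 M), 80 °C
Reagents that add atoms: none
Why: Ring‑closing olefin metathesis between the vinyl ketone and the 1,1‑disubstituted alkene closes the trans‑fused seven‑membered ring as the trisubstituted enone with loss of ethylene; no stereocentre is touched.

Step 5
Reactants: 11; 12 4-acetoxybenzoic acid
Product: 13 [(3R,3aS,4S,8aS)-3-hydroxy-6,8a-dimethyl-8-oxo-3-(propan-2-yl)-1,2,3,3a,4,5,8,8a-octahydroazulen-4-yl] 4-(acetyloxy)benzoate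
Conditions: DCC, DMAP (0.2 equiv), CH2Cl2, 0 °C to rt
Reagents that add atoms: none
Why: Steglich esterification acylates only the secondary C6 hydroxyl, because the tertiary C4 hydroxyl is too hindered, and it proceeds with retention at C6.

Step 6
Reactants: 13
Product: 14 [(3R,3aS,4S,8aS)-3-hydroxy-6,8a-dimethyl-8-oxo-3-(propan-2-yl)-1,2,3,3a,4,5,8,8a-octahydroazulen-4-yl] 4-hydroxybenzoate (CNP0210039.1)
Conditions: K2CO3 (0.3 equiv), MeOH, 0 °C; quenched with aq. NH4Cl
Reagents that add atoms: none
Why: Base‑catalysed methanolysis (transesterification) cleaves the activated phenolic acetate much faster than the hindered secondary alkyl benzoate, and no stereocentre is affected.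

**Compound list**
1 | 3-methylbut-3-en-1-ol | CC(=C)CCO | starting material
2 | 3-methylbut-3-enal | CC(=C)CC=O | intermediate
3 | 3-methylcyclopent-2-en-1-one | CC1=CC(=O)CC1 | starting material
4 | methoxyallene (1-methoxypropa-1,2-diene) | COC=C=C | starting material
5 | 1-lithio-1-methoxyallene | [Li]C(OC)=C=C | intermediate
6 | (1-methoxyallenyl)dimethylaluminium | C[Al](C)C(OC)=C=C | intermediate
7 | dimethyl{[(3S)-3-(1-methoxypropa-1,2-dien-1-yl)-3-methylcyclopent-1-en-1-yl]oxy}aluminium (aluminium enolate) | C=C=C(OC)[C@@]1(C)CCC(O[Al](C)C)=C1 | intermediate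
8 | (2S,3S)-2-[(1S)-1-hydroxy-3-methylbut-3-en-1-yl]-3-(1-methoxypropa-1,2-dien-1-yl)-3-methylcyclopentan-1-one | C=C=C(OC)[C@@]1(C)CCC(=O)[C@@H]1[C@@H](O)CC(C)=C | intermediate
9 | (1R,2S,3S)-2-[(1S)-1-hydroxy-3-methylbut-3-en-1-yl]-3-(1-methoxypropa-1,2-dien-1-yl)-3-methyl-1-(propan-2-yl)cyclopentan-1-ol (allenyl ether diol) | C=C=C(OC)[C@@]1(C)CC[C@@](O)(C(C)C)[C@@H]1[C@@H](O)CC(C)=C | intermediate
10 | 1-[(1S,2S,3R)-3-hydroxy-2-[(1S)-1-hydroxy-3-methylbut-3-en-1-yl]-1-methyl-3-(propan-2-yl)cyclopentyl]prop-2-en-1-one | C=CC(=O)[C@@]1(C)CC[C@@](O)(C(C)C)[C@@H]1[C@@H](O)CC(C)=C | intermediate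
11 | (1R,3aS,8S,8aS)-1,8-dihydroxy-3a,6-dimethyl-1-(propan-2-yl)-1,2,3,3a,8,8a-hexahydroazulen-4(7H)-one | CC1=CC(=O)[C@@]2(C)CC[C@@](O)(C(C)C)[C@@H]2[C@@H](O)C1 | intermediate
12 | 4-acetoxybenzoic acid | CC(=O)Oc1ccc(cc1)C(=O)O | starting material
13 | [(3R,3aS,4S,8aS)-3-hydroxy-6,8a-dimethyl-8-oxo-3-(propan-2-yl)-1,2,3,3a,4,5,8,8a-octahydroazulen-4-yl] 4-(acetyloxy)benzoate | CC1=CC(=O)[C@@]2(C)CC[C@@](O)(C(C)C)[C@@H]2[C@@H](OC(=O)c2ccc(OC(C)=O)cc2)C1 | intermediate
14 | [(3R,3aS,4S,8aS)-3-hydroxy-6,8a-dimethyl-8-oxo-3-(propan-2-yl)-1,2,3,3a,4,5,8,8a-octahydroazulen-4-yl] 4-hydroxybenzoate | CC1=CC(=O)[C@@]2(C)CC[C@@](O)(C(C)C)[C@@H]2[C@@H](OC(=O)c2ccc(O)cc2)C1 | target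

**Step count**
Total steps: 6. Longest linear sequence: 6 steps (1 → 2 → 8 → 10 → 11 → 13 → 14); 5 steps from the enone 3.

**Three steps most likely to fail**

Step 2 is the main risk. Transfer of a 1‑methoxyallenyl group from aluminium through copper is untested and could give propargyl or methyl transfer or low enantioselectivity. The trans selectivity at C5 also rests on the methoxyallenyl group being effectively larger than methyl. The fallback sets out from 5 and swaps the roles of the two groups at C1. Compound 5 is added 1,2 to commercial 3‑ethoxycyclopent‑2‑en‑1‑one to give 3-ethoxy-1-(1-methoxypropa-1,2-dien-1-yl)cyclopent-2-en-1-ol F1. A buffered (pH 5) work‑up loses ethanol and gives the transposed enone 3-(1-methoxypropa-1,2-dien-1-yl)cyclopent-2-en-1-one F2 (Stork–Danheiser sequence), so the reversed‑polarity C1–C10 bond is made by a plain carbonyl addition. The quaternary centre is then made by Cu(OTf)2/chiral carbene‑catalysed enantioselective 1,4‑addition of Me3Al to F2, a well‑precedented reaction type, with the ligand antipode that gives the (S) centre. This gives the same dimethylaluminium enolate, so the fallback comes back to the route at 7 and continues to 8 by the aldol with 2.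

Step 3 could suffer from retro‑aldol of the aldolate, from enolisation or reduction by i-PrCeCl2, or from poor facial control under chelation. The fallback sets out from 8. The aldol hydroxyl is silylated (TESOTf, 2,6‑lutidine) to (2S,3S)-3-(1-methoxypropa-1,2-dien-1-yl)-3-methyl-2-[(1S)-3-methyl-1-(triethylsilyloxy)but-3-en-1-yl]cyclopentan-1-one F3. i-PrCeCl2 is added to this non‑chelating ketone, which cannot undergo retro‑aldol, to give (1R,2S,3S)-3-(1-methoxypropa-1,2-dien-1-yl)-3-methyl-2-[(1S)-3-methyl-1-(triethylsilyloxy)but-3-en-1-yl]-1-(propan-2-yl)cyclopentan-1-ol F4. The same aqueous HCl work‑up removes the silyl group and unmasks the vinyl ketone, so the fallback comes back at 10.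

Step 4 pairs an electron‑poor vinyl ketone next to a quaternary carbon with a 1,1‑disubstituted alkene, which may be slow or lead to dimers. The fallback sets out from 10. Luche reduction (NaBH4, CeCl3·7H2O, MeOH) gives the allylic alcohol 1-[(1S,2S,3R)-3-hydroxy-2-[(1S)-1-hydroxy-3-methylbut-3-en-1-yl]-1-methyl-3-(propan-2-yl)cyclopentyl]prop-2-en-1-ol F5 as a mixture at the new carbinol. Ring‑closing metathesis of this more reactive allylic alcohol gives (1R,3aS,8S,8aS)-3a,6-dimethyl-1-(propan-2-yl)-1,2,3,3a,4,7,8,8a-octahydroazulene-1,4,8-triol F6 (epimers at C4 of the azulene). Chemoselective allylic oxidation with MnO2 in CH2Cl2 then comes back to the route at 11.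

**Further compounds**
F1 | step 2 | 3-ethoxy-1-(1-methoxypropa-1,2-dien-1-yl)cyclopent-2-en-1-ol (racemic) | CCOC1=CC(O)(CC1)C(OC)=C=C
F2 | step 2 | 3-(1-methoxypropa-1,2-dien-1-yl)cyclopent-2-en-1-one | C=C=C(OC)C1=CC(=O)CC1
F3 | step 3 | (2S,3S)-3-(1-methoxypropa-1,2-dien-1-yl)-3-methyl-2-[(1S)-3-methyl-1-(triethylsilyloxy)but-3-en-1-yl]cyclopentan-1-one | C=C=C(OC)[C@@]1(C)CCC(=O)[C@@H]1[C@@H](O[Si](CC)(CC)CC)CC(C)=C
F4 | step 3 | (1R,2S,3S)-3-(1-methoxypropa-1,2-dien-1-yl)-3-methyl-2-[(1S)-3-methyl-1-(triethylsilyloxy)but-3-en-1-yl]-1-(propan-2-yl)cyclopentan-1-ol | C=C=C(OC)[C@@]1(C)CC[C@@](O)(C(C)C)[C@@H]1[C@@H](O[Si](CC)(CC)CC)CC(C)=C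
F5 | step 4 | 1-[(1S,2S,3R)-3-hydroxy-2-[(1S)-1-hydroxy-3-methylbut-3-en-1-yl]-1-methyl-3-(propan-2-yl)cyclopentyl]prop-2-en-1-ol (carbinol epimers) | C=CC(O)[C@@]1(C)CC[C@@](O)(C(C)C)[C@@H]1[C@@H](O)CC(C)=C
F6 | step 4 | (1R,3aS,8S,8aS)-3a,6-dimethyl-1-(propan-2-yl)-1,2,3,3a,4,7,8,8a-octahydroazulene-1,4,8-triol (C4 epimers) | CC1=CC(O)[C@@]2(C)CC[C@@](O)(C(C)C)[C@@H]2[C@@H](O)C1
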